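Ring C (the gem-dimethylcyclopentane) shares with ring B (the cyclopentanone) only the bond between the bridgehead carbon common to all three rings (alpha to the ring B ketone) and the adjacent ring-fusion CH; its other three carbons (CH2, the CH bearing the hydroxyisopropyl group, CMe2) form a 2-substituted allyl unit. Ring C is disconnected there: one palladium-catalysed, ligand-controlled (3+2) annulation adds a dimethyl-substituted trimethylenemethane unit across the alkene of tert-butyl 5-oxocyclopent-1-ene-1-carboxylate, forming both ring C bonds, the cis fusion and both fusion stereocentres. The donor is an allylic acetate with a CMe2(OAc) terminus and a CH2SiMe3 arm. The exocyclic methylene left behind becomes the hydroxyisopropyl group; the ester carbon closes ring A.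

Key step: step 3

Remark on names: ring A is the six-membered enolised acyl-dione ring. The bicyclic intermediates are numbered as pentalenes: C1 = CMe2, C2 = side-chain carbon, C3 = CH2, C3a = ester-bearing fusion carbon, C4 = ketone carbon, C5 and C6 = CH2, C6a = fusion CH. The convex face is the face of the C3a ester and H6a; the concave face is the one turned towards the other ring.

Assumption: both enantiomers of the phosphoramidite ligand are available, and the one that delivers the (3aS,6aS) adduct is chosen after a test run, because the sense of induction with this donor is not established.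

Step 1
Reactants: 1 tert-butyl 2-oxocyclopentane-1-carboxylate
Product: 4 tert-butyl 5-oxocyclopent-1-ene-1-carboxylate, via selenide 2 (not isolated), via selenoxide 3 (not isolated)
Conditions: PhSeCl, pyridine, CH2Cl2, 0 °C; then 30 % H2O2, 0 °C → rt; used at once
Reagents that add atoms: benzeneselenenyl chloride Cl[Se]c1ccccc1 (selenium and phenyl, present in 2 and 3 only); hydrogen peroxide OO (oxygen of 3 only)
Why: Alpha-selenenylation of the beta-keto ester followed by selenoxide syn-elimination, which can only run into the ring CH2 and so should give the 2-alkoxycarbonyl enone; no stereocentre remains.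

Step 2
Reactants: 5 (2-bromoprop-2-en-1-yl)trimethylsilane; 6 acetone
Product: 8 2-methyl-3-[(trimethylsilyl)methyl]but-3-en-2-yl acetate, via tertiary alcohol 7 (not isolated)
Conditions: Mg, THF, rt; 6, 0 °C; then Ac2O, DMAP (cat.), 0 °C → rt
Reagents that add atoms: acetic anhydride CC(=O)OC(C)=O
Why: Magnesium insertion gives the 2-(silylmethyl)vinyl Grignard reagent, whose 1,2-addition to acetone forms the tertiary alkoxide that is acetylated in the same flask (Grignard addition, then O-acylation); no stereocentre is formed.

Step 3
Reactants: 4 tert-butyl 5-oxocyclopent-1-ene-1-carboxylate; 8 2-methyl-3-[(trimethylsilyl)methyl]but-3-en-2-yl acetate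
Product: 9 tert-butyl (3aS,6aS)-1,1-dimethyl-2-methylidene-4-oxooctahydropentalene-3a-carboxylate (cis-fused)
Conditions: Pd(dba)2 (5 mol %), chiral BINOL-derived phosphoramidite of a trans-2,5-diarylpyrrolidine (10 mol %), PhMe, 0 °C → rt
Reagents that add atoms: none
Why: Zerovalent palladium ionises the tertiary allylic acetate of 8 and the acetate set free removes the silyl group, which gives a zwitterionic trimethylenemethane–palladium complex; its carbanionic carbon adds to the enone beta carbon of 4, and the beta-keto ester enolate so formed then attacks the π-allyl terminus and releases the catalyst. The closest known reaction type is the palladium-catalysed trimethylenemethane (3+2) cycloaddition to 2-alkoxycarbonyl cycloalkenones under chiral phosphoramidite control, applied here with a gem-dimethyl donor in place of the usual unsubstituted or monosubstituted ones. Ring C closes in the second event as a five-membered ring by C-alkylation of the enolate at the allyl terminus, with palladium leaving from outside the new ring (5-exo-tet-like). C6a is set in the conjugate addition, where the chiral phosphoramidite on palladium chooses the enone face, and C3a follows in the ring closure because the five–five fusion can only form cis. The step needs the CMe2 terminus and not the CH2 terminus to bond to the beta carbon: substituted trimethylenemethane–palladium complexes interconvert faster than they are trapped and react through the alkyl-bearing carbon, and the beta carbon of 4 is an unhindered CH made strongly electrophilic by two carbonyl groups, so it should accept the tertiary nucleophile before the complex loses a proton to a diene.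

Step 4
Reactants: 9 tert-butyl (3aS,6aS)-1,1-dimethyl-2-methylidene-4-oxooctahydropentalene-3a-carboxylate
Product: 10 tert-butyl (3aS,6aS)-4,4-(ethylenedioxy)-1,1-dimethyl-2-methylideneoctahydropentalene-3a-carboxylate (dioxolane ketal of 9)
Conditions: (Me3SiOCH2)2, Me3SiOTf (5 mol %), CH2Cl2, −78 → −20 °C; pyridine quench
Reagents that add atoms: 1,2-bis(trimethylsilyloxy)ethane C[Si](C)(C)OCCO[Si](C)(C)C
Why: Silyl-triflate-catalysed ketalisation with the bis-silyl ether of ethylene glycol works at low temperature on hindered ketones and spares the tert-butyl ester and the 1,1-disubstituted alkene; the ketone must be masked because 9-BBN and MeMgBr would otherwise attack it.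

Step 5
Reactants: 10 dioxolane ketal of 9
Product: 12 tert-butyl (2S,3aS,6aS)-4,4-(ethylenedioxy)-2-(hydroxymethyl)-1,1-dimethyloctahydropentalene-3a-carboxylate (CH2OH on the concave face, trans to the ester), via alkylborane 11 (not isolated)
Conditions: 9-BBN, THF, 0 °C → rt; then NaOH, H2O2, 0 °C → rt
Reagents that add atoms: 9-borabicyclo[3.3.1]nonane B1C2CCCC1CCC2 (boron and its ring, present in 11 only); hydrogen peroxide OO
Why: Anti-Markovnikov hydroboration–oxidation puts boron on the exocyclic CH2 and delivers hydrogen to C2 from the convex face of the cis-diquinane, since the concave face is closed by the other ring and its dioxolane, so the CH2OH group should end up on the concave face as the target requires.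

Step 6
Reactants: 12 primary alcohol
Product: 15 tert-butyl methyl (2S,3aS,6aS)-4,4-(ethylenedioxy)-1,1-dimethyloctahydropentalene-2,3a-dicarboxylate (methyl ester at C2, concave face), via aldehyde 13 (not isolated), via acid 14 (not isolated)
Conditions: TEMPO (10 mol %), PhI(OAc)2, MeCN–aq. NaH2PO4/Na2HPO4 (pH 7), rt; then Me3SiCHN2, PhMe–MeOH, 0 °C
Reagents that add atoms: water O; trimethylsilyldiazomethane C[Si](C)(C)C=[N+]=[N-]
Why: Nitroxyl-catalysed oxidation with PhI(OAc)2 in buffered aqueous acetonitrile takes the primary alcohol through the aldehyde hydrate to the acid under near-neutral conditions that should not epimerise C2, and the diazoalkane esterifies the crude acid without base.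

Step 7
Reactants: 15 methyl ester
Product: 17 tert-butyl (2S,3aS,6aS)-2-(2-hydroxypropan-2-yl)-1,1-dimethyl-4-oxooctahydropentalene-3a-carboxylate, via ketal alcohol 16 (not isolated)
Conditions: MeMgBr (4 equiv), THF, 0 °C → rt; then 2 M HCl, THF, rt
Reagents that add atoms: methylmagnesium bromide C[Mg]Br; water O
Why: Double Grignard addition to the methyl ester gives the tertiary alcohol while the tert-butyl ester on the quaternary C3a and the ketal resist, and the acidic work-up hydrolyses the dioxolane (ketal hydrolysis) to free the C4 ketone; C2 is not changed.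

Step 8
Reactants: 17 hydroxy ketone
Product: 18 tert-butyl (2S,3aS,6aS)-1,1-dimethyl-4-oxo-2-[2-(trimethylsilyloxy)propan-2-yl]octahydropentalene-3a-carboxylate
Conditions: N-(trimethylsilyl)imidazole, CH2Cl2, rt
Reagents that add atoms: N-(trimethylsilyl)imidazole C[Si](C)(C)n1ccnc1
Why: The N-silylimidazole silylates hindered tertiary alcohols without added base and leaves ketones alone; the ether is needed because a free alkoxide on the concave face could add to the C4 ketone and start a retro-Claisen cleavage in the basic steps that follow.

Step 9
Reactants: 18 silyl ether ketone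
Product: 19 5-methyl derivative of 18 (mainly methyl on the convex face)
Conditions: LiN(iPr)2, THF, −78 °C; MeI, −78 → −40 °C
Reagents that add atoms: iodomethane CI
Why: Kinetic enolate alkylation at C5, the only enolisable position because C3a is quaternary, with methyl iodide entering mainly from the convex face; the C5 configuration does not matter since it is erased in step 10.

Step 10
Reactants: 19 5-methyl ketone; 20 acetaldehyde
Product: 21 5-(1-hydroxyethyl)-5-methyl derivative of 18 (hydroxyethyl on the convex face, cis to the ester; C5 methyl on the concave face; carbinol epimers)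
Conditions: LiN(iPr)2, THF, −78 → 0 °C; then 20, −78 °C; AcOH quench at −78 °C
Reagents that add atoms: none
Why: Aldol addition of the tetrasubstituted lithium enolate, whose concave face is blocked by the silyloxyisopropyl group on the other ring, so acetaldehyde should add from the convex face and the new quaternary C5 carries the two-carbon unit cis to the ester as ring A requires; the carbinol configuration is irrelevant.

Step 11
Reactants: 21 aldol adduct
Product: 22 tert-butyl 5-acetyl-1,1,5-trimethyl-4-oxo-2-[2-(trimethylsilyloxy)propan-2-yl]octahydropentalene-3a-carboxylate (acetyl cis to the ester)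
Conditions: Dess–Martin periodinane, NaHCO3, CH2Cl2, rt
Reagents that add atoms: none
Why: Dess–Martin oxidation of the secondary alcohol under buffered, non-basic conditions should give the non-enolisable 1,3-diketone without retro-aldol or retro-Claisen cleavage and without loss of the silyl ether.

Step 12
Reactants: 22 acetyl keto ester
Product: 23 tricyclic 1,3-diketone (ring A closed, CH2 between its two carbonyls; bridging ring B ketone; tertiary alcohol as trimethylsilyl ether)
Conditions: LiN(SiMe3)2 (2.5 equiv), THF, −78 → 40 °C; aq. NH4Cl
Reagents that add atoms: none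
Why: Intramolecular Claisen (Dieckmann-type) condensation in which the acetyl methyl group, the only enolisable site, attacks the cis tert-butyl ester in a 6-exo-trig closure of ring A driven by deprotonation of the new 1,3-diketone, while the non-nucleophilic amide base and the bulky tert-butoxide leaving group avoid retro-Claisen attack on the C4 ketone.

Step 13
Reactants: 23 tricyclic 1,3-diketone; 24 (R)-2-methylbutanoic acid
Product: 27 target compound CNP0207052.1, via enol ester 25 (not isolated), via silyl ether 26 (not isolated)
Conditions: 24, DCC, DMAP (30 mol %), CH2Cl2, rt; then 1 M HCl, MeOH–THF, rt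
Reagents that add atoms: none
Why: Carbodiimide-mediated O-acylation of the cyclic 1,3-dione followed by DMAP-catalysed O-to-C acyl migration is the standard route to 2-acyl-1,3-diones and uses the acid itself, so no ketene forms and the (R) centre should be kept; acidic methanol then cleaves the tertiary silyl ether.

Compound list
1 | tert-butyl 2-oxocyclopentane-1-carboxylate | CC(C)(C)OC(=O)C1CCCC1=O | starting material
2 | tert-butyl 2-oxo-1-(phenylselanyl)cyclopentane-1-carboxylate (racemic) | CC(C)(C)OC(=O)C1(CCCC1=O)[Se]c1ccccc1 | intermediate (not isolated)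
3 | tert-butyl 2-oxo-1-(phenylseleninyl)cyclopentane-1-carboxylate (selenoxide of 2) | CC(C)(C)OC(=O)C1(CCCC1=O)[Se](=O)c1ccccc1 | intermediate (not isolated)
4 | tert-butyl 5-oxocyclopent-1-ene-1-carboxylate | CC(C)(C)OC(=O)C1=CCCC1=O | intermediate
5 | (2-bromoprop-2-en-1-yl)trimethylsilane | C=C(Br)C[Si](C)(C)C | starting material
6 | acetone | CC(C)=O | starting material
7 | 2-methyl-3-[(trimethylsilyl)methyl]but-3-en-2-ol | CC(C)(O)C(=C)C[Si](C)(C)C | intermediate (not isolated)
8 | 2-methyl-3-[(trimethylsilyl)methyl]but-3-en-2-yl acetate | CC(C)(OC(C)=O)C(=C)C[Si](C)(C)C | intermediate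
9 | tert-butyl (3aS,6aS)-1,1-dimethyl-2-methylidene-4-oxooctahydropentalene-3a-carboxylate, cis-fused | CC(C)(C)OC(=O)[C@@]12CC(=C)C(C)(C)[C@@H]1CCC2=O | intermediate
10 | dioxolane ketal of 9 at C4 | CC(C)(C)OC(=O)[C@@]12CC(=C)C(C)(C)[C@@H]1CCC23OCCO3 | intermediate
11 | B-alkyl-9-borabicyclo[3.3.1]nonane from 10 (boron on the former exocyclic CH2, H2 on the convex face) | CC(C)(C)OC(=O)[C@@]12C[C@H](CB3C4CCCC3CCC4)C(C)(C)[C@@H]1CCC25OCCO5 | intermediate (not isolated)
12 | tert-butyl (2S,3aS,6aS)-4,4-(ethylenedioxy)-2-(hydroxymethyl)-1,1-dimethyloctahydropentalene-3a-carboxylate | CC(C)(C)OC(=O)[C@@]12C[C@H](CO)C(C)(C)[C@@H]1CCC23OCCO3 | intermediate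
13 | C2 aldehyde corresponding to 12 | CC(C)(C)OC(=O)[C@@]12C[C@H](C=O)C(C)(C)[C@@H]1CCC23OCCO3 | intermediate (not isolated)
14 | C2 carboxylic acid corresponding to 12 | CC(C)(C)OC(=O)[C@@]12C[C@H](C(=O)O)C(C)(C)[C@@H]1CCC23OCCO3 | intermediate (not isolated)
15 | tert-butyl methyl (2S,3aS,6aS)-4,4-(ethylenedioxy)-1,1-dimethyloctahydropentalene-2,3a-dicarboxylate | CC(C)(C)OC(=O)[C@@]12C[C@H](C(=O)OC)C(C)(C)[C@@H]1CCC23OCCO3 | intermediate
16 | tert-butyl (2S,3aS,6aS)-4,4-(ethylenedioxy)-2-(2-hydroxypropan-2-yl)-1,1-dimethyloctahydropentalene-3a-carboxylate | CC(C)(C)OC(=O)[C@@]12C[C@H](C(C)(C)O)C(C)(C)[C@@H]1CCC23OCCO3 | intermediate (not isolated)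
17 | tert-butyl (2S,3aS,6aS)-2-(2-hydroxypropan-2-yl)-1,1-dimethyl-4-oxooctahydropentalene-3a-carboxylate | CC(C)(C)OC(=O)[C@@]12C[C@H](C(C)(C)O)C(C)(C)[C@@H]1CCC2=O | intermediate
18 | trimethylsilyl ether of 17 | CC(C)(C)OC(=O)[C@@]12C[C@H](C(C)(C)O[Si](C)(C)C)C(C)(C)[C@@H]1CCC2=O | intermediate
19 | 5-methyl derivative of 18, drawn as the expected major epimer (methyl on the convex face); the other C5 epimer gives the same enolate | CC(C)(C)OC(=O)[C@@]12C[C@H](C(C)(C)O[Si](C)(C)C)C(C)(C)[C@@H]1C[C@@H](C)C2=O | intermediate
20 | acetaldehyde | CC=O | starting material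
21 | 5-(1-hydroxyethyl)-5-methyl derivative of 18, hydroxyethyl cis to the ester, carbinol centre as a mixture | CC(C)(C)OC(=O)[C@@]12C[C@H](C(C)(C)O[Si](C)(C)C)C(C)(C)[C@@H]1C[C@@](C)(C(C)O)C2=O | intermediate
22 | 5-acetyl-5-methyl derivative of 18, acetyl cis to the ester | CC(C)(C)OC(=O)[C@@]12C[C@H](C(C)(C)O[Si](C)(C)C)C(C)(C)[C@@H]1C[C@@](C)(C(C)=O)C2=O | intermediate
23 | tricyclic 1,3-diketone with ring A closed, trimethylsilyl ether (drawn as the diketo tautomer) | C1C(=O)[C@]2(C)C[C@H]3C(C)(C)[C@@H](C(C)(C)O[Si](C)(C)C)C[C@@]3(C1=O)C2=O | intermediate
24 | (R)-2-methylbutanoic acid | CC[C@@H](C)C(=O)O | starting material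
25 | (R)-2-methylbutanoyl enol ester of 23, drawn with the acyl group on the enol oxygen next to the methyl-bearing bridgehead; the regioisomeric enol ester would give the same product | C1=C(OC(=O)[C@H](C)CC)[C@]2(C)C[C@H]3C(C)(C)[C@@H](C(C)(C)O[Si](C)(C)C)C[C@@]3(C1=O)C2=O | intermediate (not isolated)
26 | trimethylsilyl ether of the target | CC[C@@H](C)C(=O)C1=C(O)[C@]2(C)C[C@H]3C(C)(C)[C@@H](C(C)(C)O[Si](C)(C)C)C[C@@]3(C1=O)C2=O | intermediate (not isolated)
27 | target CNP0207052.1: tricyclic enolised trione bearing the (R)-2-methylbutanoyl group on ring A, a bridgehead methyl group, the gem-dimethyl group and the concave-face 2-hydroxypropan-2-yl group on ring C | CC[C@@H](C)C(=O)C1=C(O)[C@]2(C)C[C@H]3C(C)(C)[C@@H](C(C)(C)O)C[C@@]3(C1=O)C2=O | target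

Total step count: 13 steps.
Longest linear sequence: 12 steps (step 1 or step 2, then steps 3 to 13).

Steps most likely to fail

1. Step 3. What may go wrong: bonding of the unsubstituted CH2 terminus instead of the CMe2 terminus to the enone beta carbon, proton loss from the tertiary π-allyl intermediate to a diene before it is trapped, or weak discrimination of the enone faces. Fallback (sets out from 4, with alcohol 7 as the source of the reagent, and returns at 9): the two bonds are made one after the other. Alcohol 7, isolated by aqueous work-up before the anhydride is added in step 2, is treated with PBr3 and pyridine (Et2O, −20 °C); bromination with allylic transposition should give [2-(bromomethyl)-3-methylbut-2-en-1-yl]trimethylsilane F1. Enone 4 and this silane undergo an enantioselective Hosomi–Sakurai conjugate allylation catalysed by Cu(OTf)2 and a C2-symmetric bis(oxazoline) (CH2Cl2, −78 °C). The allylsilane can only attack through its dimethyl-substituted gamma carbon, so the regiochemistry is fixed by the mechanism, and the product should be tert-butyl 2-[3-(bromomethyl)-2-methylbut-3-en-2-yl]-5-oxocyclopentane-1-carboxylate F2, with the ring carbon that carries the side chain configured as C6a of 9. K2CO3 in acetone then closes ring C by 5-exo-tet C-alkylation of the beta-keto ester, which can only give the cis fusion, and delivers 9.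

2. Step 5. What may go wrong: hydride delivery to the exocyclic methylene from both faces, because the borane sits on the exocyclic carbon away from the ring, which would give a mixture at C2. Fallback (sets out from 10, returns at 15): C2 is set by hydrogenation of an endocyclic alkene, where the catalyst must approach the ring face itself. Ozonolysis of 10 (O3, CH2Cl2–MeOH, −78 °C; Me2S) gives the C2 ketone, tert-butyl 4,4-(ethylenedioxy)-1,1-dimethyl-2-oxooctahydropentalene-3a-carboxylate F3. KN(SiMe3)2 and PhNTf2 (THF, −78 °C) give the only possible enol triflate, the C2–C3 alkenyl triflate F4. Methoxycarbonylation (Pd(OAc)2, PPh3, CO, MeOH, Et3N, DMF) gives the C2–C3 unsaturated methyl ester F5. Hydrogenation over palladium on carbon (Pd/C, H2, EtOAc) should add hydrogen from the convex face and give 15, from which step 7 continues.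

3. Step 12. What may go wrong: slow addition of the enolate to the hindered tert-butyl ester, so that retro-Claisen opening of the doubly activated C4 ketone by traces of alkoxide or hydroxide takes over. Fallback (sets out from 22, returns at 23): the electrophile is exchanged before the closure. Me3SiOTf and 2,6-lutidine (CH2Cl2, 0 °C) cleave the tert-butyl ester and keep the silyl ether; aqueous work-up gives the keto acid, 5-acetyl-1,1,5-trimethyl-4-oxo-2-[2-(trimethylsilyloxy)propan-2-yl]octahydropentalene-3a-carboxylic acid F6. This acid is kept cold to avoid decarboxylation and is esterified at once with Me3SiCHN2 (PhMe–MeOH, 0 °C) to the corresponding methyl ester F7. LiN(SiMe3)2 (THF, −78 °C → rt) then closes ring A on the less hindered, more electrophilic methyl ester and gives 23.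

Further compounds
F1 | step 3 | [2-(bromomethyl)-3-methylbut-2-en-1-yl]trimethylsilane | C[Si](C)(C)CC(CBr)=C(C)C
F2 | step 3 | tert-butyl 2-[3-(bromomethyl)-2-methylbut-3-en-2-yl]-5-oxocyclopentane-1-carboxylate (side-chain carbon configured as C6a of 9) | CC(C)(C)OC(=O)C1C(=O)CC[C@H]1C(C)(C)C(=C)CBr
F3 | step 5 | tert-butyl 4,4-(ethylenedioxy)-1,1-dimethyl-2-oxooctahydropentalene-3a-carboxylate | CC(C)(C)OC(=O)[C@@]12CC(=O)C(C)(C)[C@@H]1CCC23OCCO3
F4 | step 5 | C2–C3 alkenyl triflate from the C2 ketone | CC(C)(C)OC(=O)[C@@]12C=C(OS(=O)(=O)C(F)(F)F)C(C)(C)[C@@H]1CCC23OCCO3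
F5 | step 5 | C2–C3 unsaturated methyl ester | CC(C)(C)OC(=O)[C@@]12C=C(C(=O)OC)C(C)(C)[C@@H]1CCC23OCCO3
F6 | step 12 | 5-acetyl-1,1,5-trimethyl-4-oxo-2-[2-(trimethylsilyloxy)propan-2-yl]octahydropentalene-3a-carboxylic acid | OC(=O)[C@@]12C[C@H](C(C)(C)O[Si](C)(C)C)C(C)(C)[C@@H]1C[C@@](C)(C(C)=O)C2=O
F7 | step 12 | methyl ester of the keto acid (methyl analogue of 22) | COC(=O)[C@@]12C[C@H](C(C)(C)O[Si](C)(C)C)C(C)(C)[C@@H]1C[C@@](C)(C(C)=O)C2=O
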